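**Retrosynthetic overview**
1. Feature: in ring A (central benzene; C1 carries the 2-(3-methoxyphenyl)ethyl bridge, C2/C4/C6 the 4-hydroxybenzyl groups, C3 the OH, C5 the OMe), C4 lies between the two oxygen-bearing carbons C3 and C5. C3–C4–C5 is therefore a masked 1,3-diketone, and removing C4 joins C3 to C5 as the vicinal carbonyls of a five-membered ring C3–C2–C1–C6–C5.
2. Key disconnection: C3–C4 and C4–C5 are formed together by inserting the carbon of a 2-arylethyl diazoalkane between the carbonyls of a fully substituted cyclopent-3-ene-1,2-dione (acyl shift, loss of N2, enolisation to the symmetric resorcinol). Mono-O-methylation and threefold debenzylation finish the synthesis.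
3. The ene-dione comes from a 2,3,4-trisubstituted cyclopentenone by α'-hydroxylation and alcohol oxidation. The cyclopentenone comes from cyclopentane-1,3-dione by reductive benzylation, enol etherification, α'-benzylation and Grignard addition with 1,3-carbonyl transposition, so each substituent is placed without a regiochemical choice.
4. The diazoalkane comes from O-benzyltyramine through its N-nitrosourea, made cold and free of Lewis bases.
5. Ring order: all aryl rings and the five-membered carbocycle are bought. Ring A is the only ring formed, last, by expansion of that carbocycle.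

Key step: step 10

Assumption: the target is achiral. Every sp3 ring centre of the intermediates is racemic (or a diastereomer mixture) and ends as an sp2 carbon of ring A, so configuration is drawn only for the acyloin of step 5 (relative, trans).

**Step 1**
Reactants: 1 cyclopentane-1,3-dione; 2 4-(benzyloxy)benzaldehyde
Product: 4 2-[4-(benzyloxy)benzyl]cyclopentane-1,3-dione, via arylidene dione 3 (not isolated)
Conditions: Hantzsch ester (diethyl 2,6-dimethyl-1,4-dihydropyridine-3,5-dicarboxylate, 1.0 equiv), L-proline (10 mol %), CH2Cl2, rt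
Reagents that add atoms: none
Why: Proline-catalysed Knoevenagel condensation gives the strongly electrophilic arylidene dione 3, which the Hantzsch ester reduces in situ by conjugate hydride transfer (three-component reductive alkylation), so mono-C-benzylation is obtained without the O-alkylation and double alkylation that trouble direct benzylation of cyclic 1,3-diones; no stereocentre is formed.

**Step 2**
Reactants: 4 2-[4-(benzyloxy)benzyl]cyclopentane-1,3-dione
Product: 5 2-[4-(benzyloxy)benzyl]-3-(2-methylpropoxy)cyclopent-2-en-1-one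
Conditions: i-BuOH (5 equiv), TsOH·H2O (5 mol %), toluene, reflux, Dean–Stark
Reagents that add atoms: 2-methylpropan-1-ol, CC(C)CO
Why: Acid-catalysed enol etherification of a cyclic 1,3-dione with azeotropic removal of water; the two carbonyl groups of 4 are equivalent, so only one vinylogous ester can form, and the aryl benzyl ether tolerates catalytic TsOH.

**Step 3**
Reactants: 5 2-[4-(benzyloxy)benzyl]-3-(2-methylpropoxy)cyclopent-2-en-1-one; 6 4-(benzyloxy)benzyl bromide
Product: 8 2,5-bis[4-(benzyloxy)benzyl]-3-(2-methylpropoxy)cyclopent-2-en-1-one (racemic), via lithium enolate 7 (not isolated)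
Conditions: LiN(iPr)2 (1.1 equiv), THF, −78 °C; then 6, −78 → −20 °C
Reagents that add atoms: none
Why: Stork–Danheiser kinetic alkylation: the amide base removes an α'-proton (C5) of the vinylogous ester and the cross-conjugated enolate 7 is trapped at carbon by the reactive benzylic bromide; the new C5 centre is formed racemic and is later lost on aromatisation.

**Step 4**
Reactants: 8 2,5-bis[4-(benzyloxy)benzyl]-3-(2-methylpropoxy)cyclopent-2-en-1-one; 9 1-(2-bromoethyl)-3-methoxybenzene
Product: 12 2,4-bis[4-(benzyloxy)benzyl]-3-[2-(3-methoxyphenyl)ethyl]cyclopent-2-en-1-one (racemic), via Grignard reagent 10 (not isolated), via tertiary carbinol 11 (not isolated)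
Conditions: 9, Mg, THF, rt; LaCl3·2LiCl (1.0 equiv), 8, THF, 0 °C; then 2 M aq HCl, THF, rt
Reagents that add atoms: water, O
Why: Grignard 1,2-addition to the vinylogous ester carbonyl, with LaCl3·2LiCl raising carbonyl electrophilicity so that addition outruns enolisation of the hindered ketone, is followed by acid-induced Stork–Danheiser 1,3-carbonyl transposition (ionisation of the tertiary allylic alcohol, capture by water, loss of isobutanol), which places the arylethyl group on the β-carbon between the two benzylated carbons without any regiochemical choice; the carbinol centre disappears and the remaining C4 centre is racemic.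

**Step 5**
Reactants: 12 2,4-bis[4-(benzyloxy)benzyl]-3-[2-(3-methoxyphenyl)ethyl]cyclopent-2-en-1-one
Product: 14 trans-2,4-bis[4-(benzyloxy)benzyl]-5-hydroxy-3-[2-(3-methoxyphenyl)ethyl]cyclopent-2-en-1-one (racemic; any cis isomer is carried on), via potassium dienolate 13 (not isolated)
Conditions: KN(SiMe3)2 (1.05 equiv), THF, −78 °C; 2-(benzenesulfonyl)-3-phenyloxaziridine (1.2 equiv), −78 °C; sat. aq NH4Cl
Reagents that add atoms: 2-(benzenesulfonyl)-3-phenyloxaziridine, O=S(=O)(c1ccccc1)N1OC1c1ccccc1
Why: Davis oxidation of the kinetic α'-enolate: the hindered potassium amide deprotonates the only α'-CH2 at low temperature and the dienolate 13 attacks the oxaziridine oxygen from the face opposite the C4 benzyl group, so the trans acyloin should prevail, although this centre is removed in the next step.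

**Step 6**
Reactants: 14 trans-2,4-bis[4-(benzyloxy)benzyl]-5-hydroxy-3-[2-(3-methoxyphenyl)ethyl]cyclopent-2-en-1-one
Product: 15 3,5-bis[4-(benzyloxy)benzyl]-4-[2-(3-methoxyphenyl)ethyl]cyclopent-3-ene-1,2-dione (racemic)
Conditions: Dess–Martin periodinane (1.2 equiv), CH2Cl2, 0 °C; rapid cold work-up, used at once
Reagents that add atoms: none
Why: Dess–Martin oxidation of an α-hydroxy ketone to the 1,2-diketone under mild, essentially neutral and non-aqueous conditions is placed last because the ene-dione has an acidic ring C–H and is best kept from base, water and heat; direct enolisation would give a 2-hydroxycyclopentadienone and is therefore disfavoured, which should keep both carbonyl groups intact.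

**Step 7**
Reactants: 16 2-[4-(benzyloxy)phenyl]ethan-1-amine hydrochloride
Product: 17 1-{2-[4-(benzyloxy)phenyl]ethyl}urea
Conditions: KOCN (1.5 equiv), H2O/EtOH, 70 °C
Reagents that add atoms: potassium cyanate, [K+].[O-]C#N
Why: Wöhler-type urea synthesis: the ammonium salt protonates cyanate and the free amine adds to the isocyanic acid so formed.

**Step 8**
Reactants: 17 1-{2-[4-(benzyloxy)phenyl]ethyl}urea
Product: 18 1-{2-[4-(benzyloxy)phenyl]ethyl}-1-nitrosourea
Conditions: NaNO2 (1.5 equiv), HCO2H, 0 °C; ice-water, filtration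
Reagents that add atoms: sodium nitrite, [Na+].[O-]N=O
Why: N-Nitrosation of a monoalkylurea with nitrous acid takes place on the more nucleophilic alkyl-bearing nitrogen (the standard preparation of N-alkyl-N-nitrosoureas), and the alkoxyarene is not nitrosated by this weakly acidic medium at 0 °C.

**Step 9**
Reactants: 18 1-{2-[4-(benzyloxy)phenyl]ethyl}-1-nitrosourea
Product: 19 1-(benzyloxy)-4-(2-diazoethyl)benzene (kept as a dried, titrated toluene solution)
Conditions: 40 % aq KOH, toluene, 0 °C; organic layer decanted, dried over KOH pellets, titrated with benzoic acid, kept at −20 °C or below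
Reagents that add atoms: none
Why: Base-induced cleavage of an N-alkyl-N-nitrosourea, the classical diazoalkane synthesis: hydroxide expels cyanate, the diazotate loses hydroxide and the diazoalkane passes into the toluene layer, a cold route preferred to sulfonylhydrazone thermolysis because a non-volatile primary diazoalkane with β-hydrogens would not survive heating and because the solution obtained is free of Lewis bases that would block Sc(OTf)3.

**Step 10**
Reactants: 15 3,5-bis[4-(benzyloxy)benzyl]-4-[2-(3-methoxyphenyl)ethyl]cyclopent-3-ene-1,2-dione; 19 1-(benzyloxy)-4-(2-diazoethyl)benzene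
Product: 22 2,4,6-tris[4-(benzyloxy)benzyl]-5-[2-(3-methoxyphenyl)ethyl]benzene-1,3-diol, via diazonium betaine 20 (not isolated), via cyclohexenedione tautomer 21 (not isolated)
Conditions: Sc(OTf)3 (10 mol %), toluene/CH2Cl2, −78 °C, 19 (1.1 equiv) added slowly, → 0 °C
Reagents that add atoms: none
Why: Proposed new method: Sc(OTf)3 chelates the s-cis 1,2-dione of 15, the diazo carbon of 19 adds to an activated carbonyl (most likely the non-conjugated one next to the sp3 ring carbon) to give betaine 20, and the neighbouring acyl carbon shifts to the diazonium-bearing carbon as N2 departs, which creates the C3–C4 and C4–C5 bonds of ring A. The closest known reaction types are the Lewis-acid-catalysed Tiffeneau–Demjanov-type homologation of cycloalkanones and cyclic 1,2-dicarbonyl compounds with diazoalkanes, the diazoalkane expansion of indane-1,2,3-trione to 3-alkyl-2-hydroxy-1,4-naphthoquinones by acyl shift, and the Meinwald-type acyl shift of α,β-epoxy ketones to 1,3-dicarbonyl compounds, but none has been applied to a cyclopent-3-ene-1,2-dione or used to make a benzene ring. Ring A thus arises by one-carbon ring expansion of the five-membered carbocycle through a 1,2-shift and not by cyclisation, and the cyclohex-4-ene-1,3-dione 21 that results is the diketo tautomer of a resorcinol, so two enolisations deliver 22. No stereocentre is set, since the sp3 centres of 15, 20 and 21 all end as sp2 carbons of ring A. The step needs acyl migration to win over migration of the other ring carbon (which would end in an isomeric catechol) and over epoxide closure; the rival migrating carbon is a benzyl-branched methine, the kind of hindered carbon that migrates reluctantly in diazoalkane insertions, the acyl carbon is flat and unhindered, and a spiro-epoxide, if formed, is an α,β-epoxy ketone that the same Lewis acid should open towards 21 by acyl shift. Site selectivity between the two carbonyl groups is not needed because attack at either one followed by acyl shift gives the same mirror-symmetric product, the tetrasubstituted electron-poor alkene is a poor dipolarophile, and slow addition of a slight excess of 19 to 15 limits O-alkylation of the hindered phenols of 22.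

**Step 11**
Reactants: 22 2,4,6-tris[4-(benzyloxy)benzyl]-5-[2-(3-methoxyphenyl)ethyl]benzene-1,3-diol
Product: 23 2,4,6-tris[4-(benzyloxy)benzyl]-3-methoxy-5-[2-(3-methoxyphenyl)ethyl]phenol
Conditions: MeI (1.0 equiv), K2CO3 (1.0 equiv), DMF, rt; recovered 22 recycled
Reagents that add atoms: iodomethane, CI
Why: Williamson O-methylation of a phenoxide; the two hydroxyl groups of 22 are related by the mirror plane through C1 and C4 of ring A, so either one gives the same monoether, and limiting base and MeI to one equivalent keeps the second alkylation down while unreacted 22 is recycled.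

**Step 12**
Reactants: 23 2,4,6-tris[4-(benzyloxy)benzyl]-3-methoxy-5-[2-(3-methoxyphenyl)ethyl]phenol
Product: 24 2,4,6-tris(4-hydroxybenzyl)-3-methoxy-5-[2-(3-methoxyphenyl)ethyl]phenol (target, CNP0285788.0)
Conditions: H2 (1 atm), Pd/C (10 wt %), EtOAc/MeOH, rt
Reagents that add atoms: none
Why: Catalytic hydrogenolysis of aryl benzyl ethers; the diarylmethane and bibenzyl C–C bonds, the two methyl ethers and the arenes are inert under one atmosphere of hydrogen at room temperature.

**Compound list**
1 | cyclopentane-1,3-dione | O=C1CCC(=O)C1 | starting material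
2 | 4-(benzyloxy)benzaldehyde | O=Cc1ccc(OCc2ccccc2)cc1 | starting material
3 | 2-[4-(benzyloxy)benzylidene]cyclopentane-1,3-dione | O=C1CCC(=O)C1=Cc1ccc(OCc2ccccc2)cc1 | intermediate (not isolated)
4 | 2-[4-(benzyloxy)benzyl]cyclopentane-1,3-dione | O=C1CCC(=O)C1Cc1ccc(OCc2ccccc2)cc1 | intermediate
5 | 2-[4-(benzyloxy)benzyl]-3-(2-methylpropoxy)cyclopent-2-en-1-one | CC(C)COC1=C(Cc2ccc(OCc3ccccc3)cc2)C(=O)CC1 | intermediate
6 | 4-(benzyloxy)benzyl bromide | BrCc1ccc(OCc2ccccc2)cc1 | starting material
7 | lithium 2-[4-(benzyloxy)benzyl]-3-(2-methylpropoxy)cyclopenta-1,4-dien-1-olate (α'-enolate of 5) | [Li]OC1=CCC(OCC(C)C)=C1Cc1ccc(OCc2ccccc2)cc1 | intermediate (not isolated)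
8 | 2,5-bis[4-(benzyloxy)benzyl]-3-(2-methylpropoxy)cyclopent-2-en-1-one (racemic) | CC(C)COC1=C(Cc2ccc(OCc3ccccc3)cc2)C(=O)C(Cc2ccc(OCc3ccccc3)cc2)C1 | intermediate
9 | 1-(2-bromoethyl)-3-methoxybenzene | COc1cccc(CCBr)c1 | starting material
10 | [2-(3-methoxyphenyl)ethyl]magnesium bromide | COc1cccc(CC[Mg]Br)c1 | intermediate (not isolated)
11 | 2,5-bis[4-(benzyloxy)benzyl]-1-[2-(3-methoxyphenyl)ethyl]-3-(2-methylpropoxy)cyclopent-2-en-1-ol (diastereomer mixture) | CC(C)COC1=C(Cc2ccc(OCc3ccccc3)cc2)C(O)(CCc2cccc(OC)c2)C(Cc2ccc(OCc3ccccc3)cc2)C1 | intermediate (not isolated)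
12 | 2,4-bis[4-(benzyloxy)benzyl]-3-[2-(3-methoxyphenyl)ethyl]cyclopent-2-en-1-one (racemic) | O=C1CC(Cc2ccc(OCc3ccccc3)cc2)C(CCc2cccc(OC)c2)=C1Cc1ccc(OCc2ccccc2)cc1 | intermediate
13 | potassium α'-dienolate of 12 | [K]OC1=CC(Cc2ccc(OCc3ccccc3)cc2)C(CCc2cccc(OC)c2)=C1Cc1ccc(OCc2ccccc2)cc1 | intermediate (not isolated)
14 | trans-2,4-bis[4-(benzyloxy)benzyl]-5-hydroxy-3-[2-(3-methoxyphenyl)ethyl]cyclopent-2-en-1-one (racemic, one enantiomer drawn) | O=C1[C@H](O)[C@@H](Cc2ccc(OCc3ccccc3)cc2)C(CCc2cccc(OC)c2)=C1Cc1ccc(OCc2ccccc2)cc1 | intermediate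
15 | 3,5-bis[4-(benzyloxy)benzyl]-4-[2-(3-methoxyphenyl)ethyl]cyclopent-3-ene-1,2-dione (racemic) | O=C1C(=O)C(Cc2ccc(OCc3ccccc3)cc2)=C(CCc2cccc(OC)c2)C1Cc1ccc(OCc2ccccc2)cc1 | intermediate
16 | 2-[4-(benzyloxy)phenyl]ethan-1-amine hydrochloride (O-benzyltyramine hydrochloride) | Cl.NCCc1ccc(OCc2ccccc2)cc1 | starting material
17 | 1-{2-[4-(benzyloxy)phenyl]ethyl}urea | NC(=O)NCCc1ccc(OCc2ccccc2)cc1 | intermediate
18 | 1-{2-[4-(benzyloxy)phenyl]ethyl}-1-nitrosourea | NC(=O)N(N=O)CCc1ccc(OCc2ccccc2)cc1 | intermediate
19 | 1-(benzyloxy)-4-(2-diazoethyl)benzene | [N-]=[N+]=CCc1ccc(OCc2ccccc2)cc1 | intermediate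
20 | diazonium betaine from addition of 19 to the non-conjugated carbonyl of 15 (drawn metal-free, diastereomer mixture) | [O-]C1(C(Cc2ccc(OCc3ccccc3)cc2)[N+]#N)C(=O)C(Cc2ccc(OCc3ccccc3)cc2)=C(CCc2cccc(OC)c2)C1Cc1ccc(OCc2ccccc2)cc1 | intermediate (not isolated)
21 | 2,4,6-tris[4-(benzyloxy)benzyl]-5-[2-(3-methoxyphenyl)ethyl]cyclohex-4-ene-1,3-dione (diastereomer mixture) | O=C1C(Cc2ccc(OCc3ccccc3)cc2)C(=O)C(Cc2ccc(OCc3ccccc3)cc2)=C(CCc2cccc(OC)c2)C1Cc1ccc(OCc2ccccc2)cc1 | intermediate (not isolated)
22 | 2,4,6-tris[4-(benzyloxy)benzyl]-5-[2-(3-methoxyphenyl)ethyl]benzene-1,3-diol | COc1cccc(CCc2c(Cc3ccc(OCc4ccccc4)cc3)c(O)c(Cc3ccc(OCc4ccccc4)cc3)c(O)c2Cc2ccc(OCc3ccccc3)cc2)c1 | intermediate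
23 | 2,4,6-tris[4-(benzyloxy)benzyl]-3-methoxy-5-[2-(3-methoxyphenyl)ethyl]phenol | COc1cccc(CCc2c(Cc3ccc(OCc4ccccc4)cc3)c(O)c(Cc3ccc(OCc4ccccc4)cc3)c(OC)c2Cc2ccc(OCc3ccccc3)cc2)c1 | intermediate
24 | 2,4,6-tris(4-hydroxybenzyl)-3-methoxy-5-[2-(3-methoxyphenyl)ethyl]phenol | COc1cccc(CCc2c(Cc3ccc(O)cc3)c(O)c(Cc3ccc(O)cc3)c(OC)c2Cc2ccc(O)cc2)c1 | target

**Total step count:** 12. **Longest linear sequence:** 9 steps (steps 1–6 and 10–12, from 1). The diazoalkane branch (steps 7–9) has 3 steps.

**Steps most likely to fail**

1. Step 10 (new method). Several processes could defeat it: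
   - migration of the methine or vinylic ring carbon in place of the acyl carbon;
   - closure of the betaine to an epoxide that does not rearrange;
   - prototropic drift of the ring alkene of 15 into the arylethyl side chain before addition, which would unmask an acidic enol that only protonates the diazoalkane;
   - acid-induced loss of N2 from 19 with hydride shift;
   - O-alkylation of the product phenols.

   The fallback uses known chemistry only, sets out from 2 and returns at 22. Aldehyde 2 is reduced with NaBH4 in MeOH to 4-(benzyloxy)benzyl alcohol F1. In parallel, commercial 3,5-bis(benzyloxy)benzaldehyde is condensed with diethyl (3-methoxybenzyl)phosphonate (NaH, THF, Horner–Wadsworth–Emmons olefination) to (E)-1,3-bis(benzyloxy)-5-[2-(3-methoxyphenyl)ethenyl]benzene F2. H2 over Pd/C in EtOAc/MeOH then saturates the alkene and removes both benzyl groups to give 5-[2-(3-methoxyphenyl)ethyl]benzene-1,3-diol F3. Threefold Friedel–Crafts benzylation of F3 with F1 (3.3 equiv, TsOH·H2O cat., 1,4-dioxane, rt to 40 °C) fills the three ring positions that are each activated by two hydroxyl groups. The singly activated methoxyphenyl ring should be left alone, and the product is 22.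

2. Step 6. The ene-dione may be lost during oxidation or isolation. Acetic acid released by the oxidant could catalyse the shift of the ring alkene to the exocyclic position. Enolisation to the cyclopentadienone level could be followed by Diels–Alder dimerisation. The hindered acyloin may also oxidise sluggishly.

   The fallback sets out from 12, bypasses 14 and returns at 15. Enone 12 is heated with tert-butoxybis(dimethylamino)methane in toluene to condense at the α'-CH2, giving (5E)-2,4-bis[4-(benzyloxy)benzyl]-5-[(dimethylamino)methylidene]-3-[2-(3-methoxyphenyl)ethyl]cyclopent-2-en-1-one F4. Dye-sensitised photooxygenation (O2, tetraphenylporphyrin, visible light, CH2Cl2, −78 °C) adds singlet oxygen to the electron-rich enamine C=C. The dioxetane fragments to 15 and dimethylformamide under neutral, cold conditions. A cold water wash removes the amide before the Lewis-acid step.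

3. Step 11. Discrimination between the first and the second O-alkylation may be poor, because the monoether is about as nucleophilic as the diol. Material would then be lost to double methylation.

   The fallback sets out from 22 and returns at 23. Acetylation (Ac2O, pyridine, DMAP) gives 2,4,6-tris[4-(benzyloxy)benzyl]-5-[2-(3-methoxyphenyl)ethyl]benzene-1,3-diyl diacetate F5. One equivalent of NaOMe in THF/MeOH at −20 °C removes a single acetate, because the phenoxide so formed makes the remaining aryl acetate a much poorer acyl donor. This gives 2,4,6-tris[4-(benzyloxy)benzyl]-3-hydroxy-5-[2-(3-methoxyphenyl)ethyl]phenyl acetate F6 as its sodium salt. MeI added to the same flask gives 2,4,6-tris[4-(benzyloxy)benzyl]-3-methoxy-5-[2-(3-methoxyphenyl)ethyl]phenyl acetate F7. Methanolysis (K2CO3 cat., MeOH) then releases 23.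

**Further compounds**
F1 | step 10 | 4-(benzyloxy)benzyl alcohol | OCc1ccc(OCc2ccccc2)cc1
F2 | step 10 | (E)-1,3-bis(benzyloxy)-5-[2-(3-methoxyphenyl)ethenyl]benzene | COc1cccc(/C=C/c2cc(OCc3ccccc3)cc(OCc3ccccc3)c2)c1
F3 | step 10 | 5-[2-(3-methoxyphenyl)ethyl]benzene-1,3-diol | COc1cccc(CCc2cc(O)cc(O)c2)c1
F4 | step 6 | (5E)-2,4-bis[4-(benzyloxy)benzyl]-5-[(dimethylamino)methylidene]-3-[2-(3-methoxyphenyl)ethyl]cyclopent-2-en-1-one | CN(C)/C=C1/C(=O)C(Cc2ccc(OCc3ccccc3)cc2)=C(CCc2cccc(OC)c2)C1Cc1ccc(OCc2ccccc2)cc1
F5 | step 11 | 2,4,6-tris[4-(benzyloxy)benzyl]-5-[2-(3-methoxyphenyl)ethyl]benzene-1,3-diyl diacetate | COc1cccc(CCc2c(Cc3ccc(OCc4ccccc4)cc3)c(OC(C)=O)c(Cc3ccc(OCc4ccccc4)cc3)c(OC(C)=O)c2Cc2ccc(OCc3ccccc3)cc2)c1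
F6 | step 11 | 2,4,6-tris[4-(benzyloxy)benzyl]-3-hydroxy-5-[2-(3-methoxyphenyl)ethyl]phenyl acetate | COc1cccc(CCc2c(Cc3ccc(OCc4ccccc4)cc3)c(O)c(Cc3ccc(OCc4ccccc4)cc3)c(OC(C)=O)c2Cc2ccc(OCc3ccccc3)cc2)c1
F7 | step 11 | 2,4,6-tris[4-(benzyloxy)benzyl]-3-methoxy-5-[2-(3-methoxyphenyl)ethyl]phenyl acetate | COc1cccc(CCc2c(Cc3ccc(OCc4ccccc4)cc3)c(OC)c(Cc3ccc(OCc4ccccc4)cc3)c(OC(C)=O)c2Cc2ccc(OCc3ccccc3)cc2)c1
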